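Amounts first: the maple run is charged with 0.0960 M of reagent, less than its 0.120 M of starting material, so reagent is the limiting reagent there. Yet target lies near 0.0494 M at 23 min, with 0.0466 M of reagent unused.

the same everywhere: free catalyst 6.00 × 10⁻⁴ M
- maple: starting material 0.120 M; reagent 0.0960 M
- cedar: starting material 0.0600 M; reagent 0.0360 M
- birch: starting material 0.120 M; reagent 0.290 M
- alder: starting material 0.120 M; reagent 0.0960 M; time 140 min

- maple run (time / min: [target] / M): 2.9: 0.0200; 5.8: 0.0312; 8.6: 0.0387; 12: 0.0436; 14: 0.0457; 17: 0.0474; 20: 0.0479; 23: 0.0494
- cedar run (time / min: [target] / M): 2.9: 0.0109; 5.8: 0.0173; 8.6: 0.0200; 12: 0.0236; 14: 0.0238; 17: 0.0249; 20: 0.0263; 23: 0.0263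
- birch run (time / min: [target] / M): 2.9: 0.0222; 5.8: 0.0355; 8.6: 0.0418; 12: 0.0467; 14: 0.0486; 17: 0.0507; 20: 0.0516; 23: 0.0532

(readings scatter by 4 × 10⁻⁴ M)

* apparent order in [starting material] of the starting rate, round the charge of the maple run (the rate where two percent of its starting material have turned into target) (one fixed amount of target, the same in the runs compared)
* apparent order in [reagent] of the starting rate, round the charge of the maple run (the rate where two percent of its starting material have turned into target)
* target in the alder run at 140 min, as a share of the starting material charged

- Overall: starting material + reagent -> target, with free catalyst as catalyst.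
- Constant volume, constant temperature.
- What is held in complexes is read along with the free species.
- An order is taken over about fifteen percent of the charge, up and down.

1. Time, by hand. The maple rise looks like a relaxation towards a plateau. Taking the last reading as the plateau, the gap left at 8.6 min gives a decay constant of 0.178 min⁻¹. That constant leaves a small gap at 23 min, so the plateau rises to 0.0502 M. Putting this back gives 0.171 min⁻¹ and a plateau of 0.0504 M.

2. The quantity carried forward is the catalyst life, the time in which the gap between plateau and [target] shrinks by the factor e: 5.85 min, as read from the maple run. I read the stop in the maple run, with reagent unused, as a loss of catalyst activity.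

3. Time, in the alder run. This flask has the maple charge, and 140 min is 23.9 lives, so my reckoning puts it at the plateau, 42.0% of its starting material.

4. Reagent. The birch run multiplies the reagent charge by 3.02, but its last reading is only 1.08 times the maple one. With a shared life, rates scale as plateaus, which gives a mean order of 0.0670. If the rate bends towards a ceiling as [reagent] rises, with the starting material held fixed, its slope is steeper at the low end, so I expect the local order round the maple charge to lie above this mean.

5. Starting material. The cedar run has half the maple starting material and less reagent, and its last reading is 0.532 of the maple one. Taking off the reagent's part leaves a mean order of 0.815.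

6. The forecast gives 0.75 in starting material, 0.12 in reagent and 42.5%, reasoning of the stop that “It looks like catalyst loss or shutdown”. Its reagent order is higher than my mean, and its starting-material order is lower than mine.

The alder run gives 42.2% at 140 min, and the orders are 0.53 in [starting material], lower than the forecast's, and 0.18 in [reagent], higher than the forecast's.

    free catalyst + starting material ⇌ catalyst-substrate complex (678.0 M⁻¹ min⁻¹, 8.340 min⁻¹)
    catalyst-substrate complex + reagent → target + free catalyst (1344 M⁻¹ min⁻¹)
    free catalyst → spent catalyst (0.1716 min⁻¹)
    2 starting material ⇌ idle substrate dimer, settled at all times (63.80 M⁻¹)

For the birch run, the catalyst life read from the maple run, with the plateau read from the birch readings, 0.0543 M, puts target at a quarter of the starting material charged at 4.71 min, and the birch run took 4.45 min.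

The numbers in the tables are simulated with made-up constants.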